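Readings and results are simulated with made-up constants; scatter was added.

In a one-step world you would take the coupling partner as the limiting reagent: at one per turn, its charge allows 40.0% of the two substrates to react. The runs stop well short of that, so look elsewhere.

| flask | left-handed substrate | right-handed substrate | coupling partner | precatalyst | remark | time |
|---|---|---|---|---|---|---|
| ochre | 1 M | 1 M | 0.80 M | 100 mM | the very flask that is asked about, followed so far |  |
| violet | 1 M | 1 M | 0.80 M | 200 mM | run made earlier |  |
| flask | 1.0 M | 1.0 M | 0.800 M | 100 mM |  | 15 h |

- ochre (time / h: left-handed substrate / %, right-handed substrate / %, left-handed product / %): 1.33: 48.3, 49.2, 0.2; 2.50: 46.5, 47.6, 3.7; 4.00: 44.4, 46.5, 6.2; 5.00: 45.1, 46.3, 6.5; 6.00: 45.2, 46.4, 5.9; 8.00: 41.8, 46.3, 4.7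
- violet (time / h: left-handed substrate / %, right-handed substrate / %, left-handed product / %): 0.833: 49.6, 48.8, 0; 1.33: 48.1, 47.7, 1.9; 2.50: 44.4, 46.7, 5.0; 4.00: 41.8, 45.3, 4.7; 6.00: 41.2, 45.7, 8.2; 10.0: 39.5, 43.0, 10.2

(readings scatter by 1 percentage point)

* part of the left-handed substrate and right-handed substrate charged together that has reacted at 15 h
* excess of left-handed product over right-handed product in the product at 15 h
* excess of right-handed substrate over left-handed substrate among what is left of the two at 15 h

- free catalyst is single-handed; left-handed substrate and right-handed substrate are mirror images of each other, charged as a racemate, each of them at the stated concentration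
- an excess is the difference of the two amounts in percent of their sum
- an excess is below zero if the other one leads

Take the givens in turn. Coupling partner and substrates stand at the same charges in both runs, so the readings cannot show what an error in them would do. Time looks weak: the reacted part in ochre reads 9.10% at 4.00 h and 8.40% at 6.00 h, inside a scatter of 1.4 percentage points. Precatalyst is the number you must know well: twice the charge in violet lifts the reacted part at 6.00 h from 8.40% to 13.1%.

So carry N, the moles of substrate consumed per mole of precatalyst charged, a turnover number. The last readings give 11.9% reacted in ochre and 17.5% in violet, and together N = 2.07. For this flask that gives a first answer of 10.3%. Go round once more: I assume N follows the mean substrate present, and this first answer lies below the 14.7% that the two last readings average, so c becomes 10.6%. The substrate losses in those same last readings give eP = 27.2%, and the balance of a racemate gives eS = eP·c/(1−c) = 3.23%.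

The forecast says c 14%, higher than mine, eP 25% and eS 4%, holding that “the catalyst is dying or being inhibited”.

The flask gives c 11.1%, eP 23.0% and eS 2.89%.

    coupling partner + precatalyst → free catalyst + spent reagent (k = 0.800 L mol⁻¹ h⁻¹)
    coupling partner + free catalyst → spent catalyst (k = 0.780 L mol⁻¹ h⁻¹)
    coupling partner + free catalyst + right-handed substrate → free catalyst + right-handed product (k = 0.730 L² mol⁻² h⁻¹)
    2 coupling partner → self-condensation product (k = 0.0160 L mol⁻¹ h⁻¹)
    coupling partner + free catalyst + left-handed substrate → free catalyst + left-handed product (k = 1.20 L² mol⁻² h⁻¹)

That makes N in this flask 2.23, against 2.07 read from the runs. Part of what holds it there is the turning of coupling partner and free catalyst into spent catalyst: the same flask without that step reaches 27.8%, not 11.1%. Carried to a neighbour flask with 0.060 M of precatalyst, this N predicts 6.68%, and that flask gives 7.03%.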